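## Retrosynthetic overview

- Target 11 comes from 10 by one-pot methanolysis of three acetates and two aryl silyl ethers; 10 comes from 9 by palladium-catalysed allylic C–H acetoxylation of the ring A allyl group (the same reaction makes dienophile 4 from 3).
- Each dioxane ring comes from oxidative dearomatisation of a catechol to an o-quinone, followed by an enantioselective dioxa-[4+2] cycloaddition with (E)-cinnamyl acetate 4. Each cycloaddition sets two stereocentres.
- The inner (2S,3S) dioxane (rings A/B) is formed first, from quinone 5 (from 4-allylcatechol 2) and 4.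
- The ring B catechol is then unmasked (7), oxidised to quinone 8 and joined with a second molecule of 4 to form the outer (2R,3R) dioxane (rings B/C). All three C6–C3 units come from eugenol 1.

Ring A carries the propenol chain, ring B is the central benzo ring, ring C is the free catechol. Benzodioxane numbering: O1, C2 (bears CH2O), C3 (bears aryl), O4. In the styrene, C-α is the benzylic alkene carbon and C-β the one next to CH2OAc.

Catalyst A: 3,3'-bis(2,4,6-triisopropylphenyl)-1,1'-binaphthyl-2,2'-diyl N-(trifluoromethylsulfonyl)phosphoramide, used as (R)-A or (S)-A.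

The sense of induction of the proposed cycloaddition is set by the catalyst enantiomer; the first run shows which one gives the (2S,3S) adduct (step 4) and which the (2R,3R) adduct (step 6).

## Route

Step 1
Reactants: 1 eugenol (4-allyl-2-methoxyphenol)
Product: 2 4-allylbenzene-1,2-diol (4-allylcatechol)
Conditions: BBr3 (2.2 equiv), CH2Cl2, −78 °C to 0 °C; then H2O
Reagents that add atoms: none
Why: Lewis-acid cleavage of an aryl methyl ether (BBr3 demethylation), in which bromide attacks the O-methyl group of the boron-bound ether; the isolated terminal alkene survives at low temperature and no stereocentre is involved.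

Step 2
Reactants: 2 4-allylbenzene-1,2-diol
Product: 3 4-allyl-1,2-bis(tert-butyldimethylsilyloxy)benzene
Conditions: TBSCl (2.5 equiv), imidazole (5 equiv), DMF, rt
Reagents that add atoms: tert-butyldimethylsilyl chloride (TBSCl), CC(C)(C)[Si](C)(C)Cl
Why: Imidazole-promoted silylation of both phenols masks the catechol against the later oxidants and keeps the arene electron-rich; no stereocentre is involved.

Step 3
Reactants: 3 4-allyl-1,2-bis(tert-butyldimethylsilyloxy)benzene
Product: 4 (E)-3-[3,4-bis(tert-butyldimethylsilyloxy)phenyl]prop-2-en-1-yl acetate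
Conditions: Pd(OAc)2 (5 mol%), 4,5-diazafluoren-9-one (5 mol%), NaOAc (20 mol%), AcOH (16 equiv), 1,4-dioxane, O2 (1 atm), 60 °C
Reagents that add atoms: acetic acid, CC(=O)O
Why: Palladium-catalysed aerobic allylic C–H acetoxylation, in which cleavage of the doubly activated benzylic/allylic C–H gives a 1-aryl-π-allylpalladium species that acetate attacks at the unsubstituted terminus, so the conjugated linear (E)-acetate results.

Step 4
Reactants: 2 4-allylbenzene-1,2-diol (2.0 equiv); 4 (E)-3-[3,4-bis(tert-butyldimethylsilyloxy)phenyl]prop-2-en-1-yl acetate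
Product: 6 [(2S,3S)-6-allyl-3-[3,4-bis(tert-butyldimethylsilyloxy)phenyl]-2,3-dihydro-1,4-benzodioxin-2-yl]methyl acetate, via 4-allyl-1,2-benzoquinone 5 (not isolated)
Conditions: 2, Ag2O (4.4 equiv), MgSO4, CH2Cl2, −20 °C, 10 min, cold filtration under argon; filtrate added over 2 h to 4 and A (5 mol%, the enantiomer that gives (2S,3S)-6), CH2Cl2–toluene 1:1, −60 °C, 36 h; Et3N quench
Reagents that add atoms: none
Why: Proposed new method: oxidative dearomatisation of 2 gives o-quinone 5, whose O=C–C=O unit acts as a dioxa-diene in a chiral Brønsted acid-catalysed inverse-electron-demand oxa-Diels–Alder reaction with the electron-rich styrene; the acid hydrogen-bonds to the more basic carbonyl (the one conjugated to the allyl-bearing carbon), so nucleophilic C-β bonds to the oxygen para to the allyl group and benzylic C-α to the meta oxygen; suprafacial addition to the E-alkene fixes the 2,3-trans relationship and the confined chiral phosphoramide counter-anion selects the alkene face, setting both stereocentres as (2S,3S) in one step; the closest known reaction types are the thermal hetero-Diels–Alder addition of o-quinones to (E)-propenylarenes giving trans-1,4-benzodioxanes and the chiral N-triflylphosphoramide-catalysed [4+2] cycloaddition of ortho-quinone methides with styrenes.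

Step 5
Reactants: 6 [(2S,3S)-6-allyl-3-[3,4-bis(tert-butyldimethylsilyloxy)phenyl]-2,3-dihydro-1,4-benzodioxin-2-yl]methyl acetate
Product: 7 [(2S,3S)-6-allyl-3-(3,4-dihydroxyphenyl)-2,3-dihydro-1,4-benzodioxin-2-yl]methyl acetate
Conditions: KHF2 (2.5 equiv), MeOH (degassed), rt, argon
Reagents that add atoms: none
Why: Chemoselective fluoride-mediated cleavage of the two aryl silyl ethers (phenoxide is a far better leaving group from silicon than alkoxide) frees the ring B catechol, while the weakly acidic medium leaves the primary acetate, the allyl group and both dioxane stereocentres untouched.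

Step 6
Reactants: 7 [(2S,3S)-6-allyl-3-(3,4-dihydroxyphenyl)-2,3-dihydro-1,4-benzodioxin-2-yl]methyl acetate; 4 (E)-3-[3,4-bis(tert-butyldimethylsilyloxy)phenyl]prop-2-en-1-yl acetate (3.0 equiv)
Product: 9 [(2S,3S)-3-[(2R,3R)-2-(acetoxymethyl)-3-[3,4-bis(tert-butyldimethylsilyloxy)phenyl]-2,3-dihydro-1,4-benzodioxin-6-yl]-6-allyl-2,3-dihydro-1,4-benzodioxin-2-yl]methyl acetate, via ring B ortho-quinone 8 (not isolated)
Conditions: 7, Ag2O (2.2 equiv), MgSO4, CH2Cl2, −20 °C, 10 min, cold filtration under argon; filtrate added over 3 h to 4 and A (10 mol%, the enantiomer that gives the new (2R,3R) ring), CH2Cl2–toluene 1:1, −60 °C to −40 °C, 48 h; Et3N quench; excess 4 recovered on silica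
Reagents that add atoms: none
Why: Proposed new method: Ag2O dearomatises the ring B catechol of 7 to o-quinone 8, which enters the same chiral acid-catalysed dioxa-Diels–Alder reaction as in step 4, now with the enantiomeric catalyst and an excess of styrene 4; the dioxane carbon on the quinone plays the role of the allyl group, so C-β again bonds to the para oxygen and C-α to the meta oxygen, the E-alkene gives the trans ring, and because both new stereocentres arise on the styrene carbons, several bonds from the existing ones, the catalyst decides the new (2R,3R) pair; the closest known reaction types are the thermal o-quinone/propenylarene hetero-Diels–Alder reaction and chiral N-triflylphosphoramide-catalysed ortho-quinone methide/styrene cycloadditions.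

Step 7
Reactants: 9 [(2S,3S)-3-[(2R,3R)-2-(acetoxymethyl)-3-[3,4-bis(tert-butyldimethylsilyloxy)phenyl]-2,3-dihydro-1,4-benzodioxin-6-yl]-6-allyl-2,3-dihydro-1,4-benzodioxin-2-yl]methyl acetate
Product: 10 [(2S,3S)-6-[(E)-3-acetoxyprop-1-enyl]-3-[(2R,3R)-2-(acetoxymethyl)-3-[3,4-bis(tert-butyldimethylsilyloxy)phenyl]-2,3-dihydro-1,4-benzodioxin-6-yl]-2,3-dihydro-1,4-benzodioxin-2-yl]methyl acetate
Conditions: Pd(OAc)2 (10 mol%), 4,5-diazafluoren-9-one (10 mol%), NaOAc (20 mol%), AcOH (16 equiv), 1,4-dioxane, O2 (1 atm), 60 °C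
Reagents that add atoms: acetic acid, CC(=O)O
Why: The same palladium-catalysed allylic C–H acetoxylation as in step 3 installs the (E)-allylic oxygen of ring A through the 1-aryl-π-allylpalladium intermediate; the four stereocentres are remote and unaffected.

Step 8
Reactants: 10 [(2S,3S)-6-[(E)-3-acetoxyprop-1-enyl]-3-[(2R,3R)-2-(acetoxymethyl)-3-[3,4-bis(tert-butyldimethylsilyloxy)phenyl]-2,3-dihydro-1,4-benzodioxin-6-yl]-2,3-dihydro-1,4-benzodioxin-2-yl]methyl acetate
Product: 11 (E)-3-[(2S,3S)-3-[(2R,3R)-3-(3,4-dihydroxyphenyl)-2-(hydroxymethyl)-2,3-dihydro-1,4-benzodioxin-6-yl]-2-(hydroxymethyl)-2,3-dihydro-1,4-benzodioxin-6-yl]prop-2-en-1-ol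
Conditions: K2CO3 (0.5 equiv), MeOH–THF 3:1 (degassed), rt, argon; AcOH to pH 6
Reagents that add atoms: none
Why: Base-catalysed transesterification removes the three acetates and methoxide-mediated silyl transfer to methanol frees the two phenols; the benzodioxanes and the E-allylic alcohol are stable to mild base, and air is excluded to protect the catechol.

## Compound list

1 | eugenol (4-allyl-2-methoxyphenol) | C=CCc1ccc(O)c(OC)c1 | starting material
2 | 4-allylbenzene-1,2-diol (4-allylcatechol) | C=CCc1ccc(O)c(O)c1 | intermediate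
3 | 4-allyl-1,2-bis(tert-butyldimethylsilyloxy)benzene | C=CCc1ccc(O[Si](C)(C)C(C)(C)C)c(O[Si](C)(C)C(C)(C)C)c1 | intermediate
4 | (E)-3-[3,4-bis(tert-butyldimethylsilyloxy)phenyl]prop-2-en-1-yl acetate | CC(=O)OC/C=C/c1ccc(O[Si](C)(C)C(C)(C)C)c(O[Si](C)(C)C(C)(C)C)c1 | intermediate
5 | 4-allyl-1,2-benzoquinone (4-allylcyclohexa-3,5-diene-1,2-dione) | C=CCC1=CC(=O)C(=O)C=C1 | intermediate (not isolated)
6 | [(2S,3S)-6-allyl-3-[3,4-bis(tert-butyldimethylsilyloxy)phenyl]-2,3-dihydro-1,4-benzodioxin-2-yl]methyl acetate | C=CCc1ccc2c(c1)O[C@@H](c1ccc(O[Si](C)(C)C(C)(C)C)c(O[Si](C)(C)C(C)(C)C)c1)[C@H](COC(C)=O)O2 | intermediate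
7 | [(2S,3S)-6-allyl-3-(3,4-dihydroxyphenyl)-2,3-dihydro-1,4-benzodioxin-2-yl]methyl acetate | C=CCc1ccc2c(c1)O[C@@H](c1ccc(O)c(O)c1)[C@H](COC(C)=O)O2 | intermediate
8 | [(2S,3S)-6-allyl-3-(3,4-dioxocyclohexa-1,5-dien-1-yl)-2,3-dihydro-1,4-benzodioxin-2-yl]methyl acetate (ring B ortho-quinone) | C=CCc1ccc2c(c1)O[C@@H](C1=CC(=O)C(=O)C=C1)[C@H](COC(C)=O)O2 | intermediate (not isolated)
9 | [(2S,3S)-3-[(2R,3R)-2-(acetoxymethyl)-3-[3,4-bis(tert-butyldimethylsilyloxy)phenyl]-2,3-dihydro-1,4-benzodioxin-6-yl]-6-allyl-2,3-dihydro-1,4-benzodioxin-2-yl]methyl acetate | C=CCc1ccc2c(c1)O[C@@H](c1ccc3c(c1)O[C@H](c1ccc(O[Si](C)(C)C(C)(C)C)c(O[Si](C)(C)C(C)(C)C)c1)[C@@H](COC(C)=O)O3)[C@H](COC(C)=O)O2 | intermediate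
10 | [(2S,3S)-6-[(E)-3-acetoxyprop-1-enyl]-3-[(2R,3R)-2-(acetoxymethyl)-3-[3,4-bis(tert-butyldimethylsilyloxy)phenyl]-2,3-dihydro-1,4-benzodioxin-6-yl]-2,3-dihydro-1,4-benzodioxin-2-yl]methyl acetate | CC(=O)OC/C=C/c1ccc2c(c1)O[C@@H](c1ccc3c(c1)O[C@H](c1ccc(O[Si](C)(C)C(C)(C)C)c(O[Si](C)(C)C(C)(C)C)c1)[C@@H](COC(C)=O)O3)[C@H](COC(C)=O)O2 | intermediate
11 | (E)-3-[(2S,3S)-3-[(2R,3R)-3-(3,4-dihydroxyphenyl)-2-(hydroxymethyl)-2,3-dihydro-1,4-benzodioxin-6-yl]-2-(hydroxymethyl)-2,3-dihydro-1,4-benzodioxin-6-yl]prop-2-en-1-ol | OC/C=C/c1ccc2c(c1)O[C@@H](c1ccc3c(c1)O[C@H](c1ccc(O)c(O)c1)[C@@H](CO)O3)[C@H](CO)O2 | target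

## Step count and risk

Total step count: 8. Longest linear sequence: 8 steps (1 → 2 → 3 → 4 → 6 → 7 → 9 → 10 → 11); compound 2 re-enters as the quinone precursor in step 4 and compound 4 re-enters as the dienophile in step 6.

The three steps most likely to fail:

**Step 4.** The catalytic asymmetric cycloaddition is new. Its regiochemistry rests only on the modest electronic bias of the allyl group, so the 7-allyl regioisomer may form alongside 6. Quinone 5 is labile and can tautomerise to a quinone methide, dimerise, or react as a carbodiene. The strong acid can also oligomerise the styrene. The fallback sets out from 2 and 4 and comes back at 6. It gives up asymmetric catalysis for a racemic cycloaddition followed by enzymatic kinetic resolution; it does not cure a poor regioisomer ratio. Quinone 5 (from 2 and Ag2O as before) and 4 are combined without acid in CH2Cl2 at 0 °C to room temperature. The uncatalysed hetero-Diels–Alder addition gives racemic trans-[6-allyl-3-[3,4-bis(tert-butyldimethylsilyloxy)phenyl]-2,3-dihydro-1,4-benzodioxin-2-yl]methyl acetate F1. Alcoholysis with immobilised Candida antarctica lipase B and n-butanol in tert-butyl methyl ether at 40 °C is expected to take the (2S,3S)-acetate. This sense is assumed by analogy with related 2-hydroxymethyl-1,4-benzodioxanes and must be confirmed on the first run. That enantiomer becomes [(2S,3S)-6-allyl-3-[3,4-bis(tert-butyldimethylsilyloxy)phenyl]-2,3-dihydro-1,4-benzodioxin-2-yl]methanol F2, which is separated on silica from the other half of F1, left behind as acetate. Ac2O, pyridine and DMAP (5 mol%) in CH2Cl2 at 0 °C return F2 to acetate 6. Should the lipase prefer the opposite enantiomer, the untouched acetate is 6 itself and no re-acetylation is needed.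

**Step 6.** This is the same unproven reaction, now with the valuable fragment as the quinone.
- Quinone 8 carries a benzylic C–H next to an aryl ether oxygen. Tautomerisation to a quinone methide would destroy the C3 stereocentre.
- The regiochemical bias of the dioxane carbon is weaker than that of an allyl group.
- The neighbouring stereocentres may give a mismatched pairing with catalyst A.

The fallback sets out from 2 and 4 and comes back at 9. It reverses the order of ring formation and the roles of the partners, so the only quinone is again the simple 5 and the elaborate fragment is the styrene. Step 4 is run with the enantiomer of A that gives [(2R,3R)-6-allyl-3-[3,4-bis(tert-butyldimethylsilyloxy)phenyl]-2,3-dihydro-1,4-benzodioxin-2-yl]methyl acetate F3. Allylic C–H acetoxylation under the conditions of step 3 gives [(2R,3R)-6-[(E)-3-acetoxyprop-1-enyl]-3-[3,4-bis(tert-butyldimethylsilyloxy)phenyl]-2,3-dihydro-1,4-benzodioxin-2-yl]methyl acetate F4. A fresh cold solution of quinone 5 (from 2, 2.5 equiv, and Ag2O) is added to F4 and A (10 mol%, of the handedness required for 9) at −60 °C. The cycloaddition builds the inner (2S,3S) ring on the new styrene and gives 9.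

**Step 7.** This is a late-stage C–H oxidation in warm acetic acid on a molecule with two acid-sensitive benzylic aryl ethers. Branched acetate, Wacker ketone and simple alkene isomerisation are possible by-products. The fallback sets out from 9 and comes back at 10. It replaces C–H oxidation by isomerisation and cross-metathesis. RuHCl(CO)(PPh3)3 (2 mol%) in toluene at 80 °C moves the double bond into conjugation and gives [(2S,3S)-3-[(2R,3R)-2-(acetoxymethyl)-3-[3,4-bis(tert-butyldimethylsilyloxy)phenyl]-2,3-dihydro-1,4-benzodioxin-6-yl]-6-[(E)-prop-1-enyl]-2,3-dihydro-1,4-benzodioxin-2-yl]methyl acetate F5. Cross-metathesis of F5 with (Z)-but-2-ene-1,4-diyl diacetate (5 equiv) and second-generation Hoveyda–Grubbs catalyst (5 mol%) in CH2Cl2 at 40 °C gives the (E)-cinnamyl acetate 10.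

Further compounds

F1 | step 4 | racemic trans-[6-allyl-3-[3,4-bis(tert-butyldimethylsilyloxy)phenyl]-2,3-dihydro-1,4-benzodioxin-2-yl]methyl acetate (1:1 mixture of 6 and its (2R,3R)-enantiomer) | C=CCc1ccc2c(c1)O[C@@H](c1ccc(O[Si](C)(C)C(C)(C)C)c(O[Si](C)(C)C(C)(C)C)c1)[C@H](COC(C)=O)O2.C=CCc1ccc2c(c1)O[C@H](c1ccc(O[Si](C)(C)C(C)(C)C)c(O[Si](C)(C)C(C)(C)C)c1)[C@@H](COC(C)=O)O2
F2 | step 4 | [(2S,3S)-6-allyl-3-[3,4-bis(tert-butyldimethylsilyloxy)phenyl]-2,3-dihydro-1,4-benzodioxin-2-yl]methanol | C=CCc1ccc2c(c1)O[C@@H](c1ccc(O[Si](C)(C)C(C)(C)C)c(O[Si](C)(C)C(C)(C)C)c1)[C@H](CO)O2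
F3 | step 6 | [(2R,3R)-6-allyl-3-[3,4-bis(tert-butyldimethylsilyloxy)phenyl]-2,3-dihydro-1,4-benzodioxin-2-yl]methyl acetate | C=CCc1ccc2c(c1)O[C@H](c1ccc(O[Si](C)(C)C(C)(C)C)c(O[Si](C)(C)C(C)(C)C)c1)[C@@H](COC(C)=O)O2
F4 | step 6 | [(2R,3R)-6-[(E)-3-acetoxyprop-1-enyl]-3-[3,4-bis(tert-butyldimethylsilyloxy)phenyl]-2,3-dihydro-1,4-benzodioxin-2-yl]methyl acetate | CC(=O)OC/C=C/c1ccc2c(c1)O[C@H](c1ccc(O[Si](C)(C)C(C)(C)C)c(O[Si](C)(C)C(C)(C)C)c1)[C@@H](COC(C)=O)O2
F5 | step 7 | [(2S,3S)-3-[(2R,3R)-2-(acetoxymethyl)-3-[3,4-bis(tert-butyldimethylsilyloxy)phenyl]-2,3-dihydro-1,4-benzodioxin-6-yl]-6-[(E)-prop-1-enyl]-2,3-dihydro-1,4-benzodioxin-2-yl]methyl acetate | C/C=C/c1ccc2c(c1)O[C@@H](c1ccc3c(c1)O[C@H](c1ccc(O[Si](C)(C)C(C)(C)C)c(O[Si](C)(C)C(C)(C)C)c1)[C@@H](COC(C)=O)O3)[C@H](COC(C)=O)O2
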